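Time first: this flask has stood for 2.5 d, and you want to know what it holds and which option pays.

| setting | midnight | noon | flask |
|---|---|---|---|
| substrate | 20 mM | 20 mM | 20 mM |
| partner | 0.80 equiv | 0.40 equiv | 0.800 equiv |
| initiator | 15 mol% | 15 mol% | 15 mol% |
| remark | the very flask that is asked about, followed so far | run made earlier |  |
| time |  |  | 2.5 d |

| run | time / h | product / % | substrate / % |
|---|---|---|---|
| midnight | 6.00 | 46.9 | 52.3 |
| midnight | 12.0 | 47.0 | 52.6 |
| midnight | 20.0 | 47.2 | 52.2 |
| midnight | 25.0 | 47.4 | 52.4 |
| midnight | 30.0 | 47.0 | 51.8 |
| midnight | 40.0 | 47.2 | 52.1 |
| noon | 0.417 | 6.2 | 93.8 |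
| noon | 0.833 | 12.1 | 88.0 |
| noon | 1.33 | 18.2 | 81.8 |
| noon | 1.50 | 20.4 | 80.0 |
| noon | 2.00 | 25.7 | 74.1 |
| noon | 2.50 | 29.6 | 71.0 |

(each reading ± 0.3 percentage points)

- product is meant together with its idle adduct B
- released group is meant together with its idle adduct A
- additions leave the volume as it is
- the numbers in the tables scatter by 0.3 percentage points (one standard deviation)
- on the list of suspects stand: initiator -> 2 initiating radical; substrate + initiating radical -> capped initiator + first chain carrier; partner + first chain carrier -> product + second chain carrier; substrate + second chain carrier -> released group + first chain carrier; 2 second chain carrier -> ended chains; partner -> decomposed reagent; partner + released group <-> idle adduct A; partner + product <-> idle adduct B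

- Saturday's: at 2.5 d take out 90% of the released group then present, then wait 20 h
- Friday's: at 2.5 d add substrate, 50.0% of the amount charged, then wait 20 h
- Tuesday's: at 2.5 d add partner, 100% of the amount charged, then wait 20 h
- Sunday's: change nothing and wait 20 h more

1. product, in percent of the substrate first charged, at 2.5 d
2. the option that brings most further product ("none" if no option brings more than 2 percentage points) (Saturday's / Friday's / Tuesday's / Sunday's / none)
3. product present, in percent of the substrate first charged, after Saturday's
4. product present, in percent of the substrate first charged, after Tuesday's

Read the noon table down its substrate column, taking ln(charged/left) divided by time: 0.153 h⁻¹ at 0.417 h, 0.151 h⁻¹ at 1.33 h, and 0.137 h⁻¹ at 2.50 h. Chain carriers are born from initiator and end two at a time. If births match deaths, their level holds, and while partner lasts each hour takes a fixed share of [substrate]. Call that share the chain speed, a pseudo-first-order constant read from the noon run. By that balance, it goes with the square root of [initiator].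

Now read the midnight table row against row. From 6.00 h to 40.0 h, product stays near 47.2% and substrate near 52.1%. At chain speed, those hours would have brought substrate down to 0.308%, so the midnight chain has stopped with substrate in hand. I take partner as the limiting reagent, and the midnight chain's working time as 4.32 h. My reckoning: product stays near 47.2%, Saturday's and Friday's bring nothing, and Tuesday's buys a second working time on the remaining substrate, reaching 72.2%.

The forecast gave 47.1% (46.8% to 47.5%), Tuesday's, 47.1% after Saturday's (46.7% to 47.7%) and 66% after Tuesday's (52% to 78%), on the ground that “Fresh partner restarts the chain”.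

The flask gives 47.1% now, 47.1% after Saturday's, and 88.3% after Tuesday's, which is above my figure by 16 percentage points.

    initiator → 2 initiating radical (k = 3.50 × 10⁻⁷ s⁻¹)
    substrate + initiating radical → capped initiator + first chain carrier (k = 2.40 × 10⁵ M⁻¹ s⁻¹)
    partner + first chain carrier → product + second chain carrier (k = 5100 M⁻¹ s⁻¹)
    substrate + second chain carrier → released group + first chain carrier (k = 2500 M⁻¹ s⁻¹)
    2 second chain carrier → ended chains (k = 3.80 × 10⁶ M⁻¹ s⁻¹)
    partner → decomposed reagent (k = 8.90 × 10⁻⁵ s⁻¹)
    partner + released group ⇌ idle adduct A, settled at all times (K = 40.0 M⁻¹)
    partner + product ⇌ idle adduct B, settled at all times (K = 56.0 M⁻¹)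

In this flask product has come to rest, but substrate has not. Ten times the time leaves product at 47.1% with partner at 0%, while substrate falls from 50.9% to 37.2% and first chain carrier grows from 2.03% to 15.8%. That drift is 5.82 × 10⁻⁴ h⁻¹, far below the chain speed of 0.151 h⁻¹. When Tuesday's partner goes in, the flask already holds that stock of first chain carrier, 2.03% against 0.0697% at 6.00 h.

Take the neighbour charged with 8.0 mM of substrate, at the same equivalents and loading: the root rule puts its chain speed at 0.0955 h⁻¹, and the same working time gives 33.8% product. Computed, that neighbour reaches 37.6%, with substrate at 60.4%.

(The data are calculated for an exercise.)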